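**Remarks on the chemistry.** The aryne precursor maps onto ring A without correction: its triflate carbon becomes C4a, its silyl carbon C8a, and Cl, OMe and OBn fall on C5, C6 and C7. 4-(Benzyloxy)-3-methoxybenzaldehyde (O-benzylvanillin) is assumed to be a catalogue compound; it is otherwise one benzylation from vanillin.

## Structural features

The target is built from two coumarin (2H-chromen-2-one) bicycles, coumarin A (unprimed) and coumarin B (primed), joined only by one ether oxygen that runs from C3 of A to C7' of B. Both bicycles carry a 6-methoxy group; C7 of A is a free phenol, whereas the C7' oxygen of B is the bridging atom. There is no stereocenter and no chirality axis, so the problem is one of connectivity and regiochemistry alone. The fragile parts are the two lactones (opened by hydroxide, alkoxides and amines), the unsubstituted C3'=C4' enoate of B (a Michael acceptor and easily hydrogenated), the free phenol, and the enol-ether-like C3–O bond. The real difficulty is the C3–O–C7' link: an ether between a vinylic carbon alpha to a lactone carbonyl and a phenolic oxygen flanked by a methoxy group, which is not convincingly made by C–O coupling of two finished coumarins. The key step exploits three facts about the pyranone of A: O1 and C4 sit on the adjacent arene carbons C8a and C4a (the two carbons of an aryne), C4 is a one-carbon unit at the formyl oxidation level, and C2–C3 with its oxygen is an alpha-aryloxyacetate. The difficult ether can therefore be inherited from a simple sp3 C–O alkylation of scopoletin.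

## Logic of the disconnections

**24 to 23.** The O7–benzyl bond is cut. A free phenol at O7 would be deprotonated by fluoride, would add to 17 and would quench organolithiums, so it travels protected. Nothing is gained in skeleton, but every earlier step is enabled. The forward cleavage must spare two aryl methyl ethers, the vinyl–aryl ether and both lactones, and must avoid hydrogen gas because of C3'=C4'.

**23 to 22.** The C5–H bond is traced back to C5–Cl. Without a substituent beside one aryne carbon, a 4,5-dialkoxyaryne is nearly unbiased and would give both the 6-OMe/7-OBn and the 7-OMe/6-OBn coumarin. A chlorine beside C4a polarizes the triple bond and is removable. The forward step is a chemoselective hydrodechlorination of a doubly ortho-substituted aryl chloride beside a benzyl ether and two enoates.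

**22 to 12, 16 and 15.** Four skeletal bonds are cut: O1–C8a and C4–C4a (arene to the oxygen and carbon of 16), then C3–C4 and O1–C2 (to the alpha-carbon and carbonyl of 15). This removes the pyranone of A in one operation, gives three pieces of comparable size, and places the C3–O–C7' ether inside 15. The forward step demands regiocontrol in the addition of 16 to 17, an enolate of 15 that tolerates coumarin B, and a defined order of events so that the enolate meets 19 and not 17.

**15 to 13 and 14.** The O7'–CH2 bond is cut. 13 has a single phenol, so the alkylation poses no selectivity question, and both partners are purchasable. The only demand is a base mild enough for the lactone.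

**12 to 10.** The S–O bond of the triflate and the carbamoyl C–O bond are cut. The oxygen that becomes the leaving group is the same one that carried the directing group. The forward cleavage and triflation must not desilylate the electron-rich arylsilane.

**10 to 7.** The C6–Si bond is cut. With chlorine already at C2, C6 is the only position ortho to the carbamate, so a single carbamate-directed metalation suffices and has no regiochemical choice to make. The demand is a low temperature, so that silylation outruns a carbamoyl shift.

**7 to 6 to 4.** The carbamate N–C(O)–O link is cut, and then the aryl C–O bond is traced to the formyl group by Dakin oxidation. The demand is aryl migration, which the para-alkoxy group favours and the ortho chlorine does not hinder.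

**4 to 1.** The C2–Cl bond is cut. Electrophilic chlorination would go para or ortho to the alkoxy groups, the wrong sites; lithiation directed by the masked formyl group together with the methoxy group places chlorine between them. The formyl group thus serves twice, as director for chlorine and as the precursor of the phenol oxygen, and 1 already carries the O-benzyl/O-methyl differentiation. The demand is metalation of the ring in preference to the benzylic CH2.

## Other disconnections considered

**Alternative 1:** The cut is at both O1–C8a and O1'–C8a', leading to the acyclic 8-O-4 dehydrodimer diacid A2.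
- *Forward key step:* a flavin photocatalyst under blue light and oxygen would isomerize both acrylic acid units by energy transfer. Single-electron oxidation would then let each carboxylate close on the ortho arene carbon para to methoxy, giving A1, which is identical with 23.
- *In favour:* both lactones form in one metal-free operation, no directing halogen is needed, and no strong base touches a coumarin. A1 is one step from the target where 22 is two. On step count and atom economy this alternative is the better plan, plausibly six steps or fewer. The ether of A2 can also be set at an sp3 stage, so on that structural point it is the equal of the chosen plan.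
- *Against:* the half of A2 that carries the aryloxy group on the alkene is an electron-rich enol ether. Its excited-state and radical-cation behaviour (photocycloaddition, oxidative cleavage by activated oxygen, stilbene-type closure) is much less predictable than that of a plain cinnamic acid. Two different cyclizations must both succeed, each with a choice between two ortho positions controlled only by substituent electronics.
- *Comparison:* the chosen plan fixes ring A regiochemistry through a single polarized aryne and buys coumarin B intact. It pays for this with the installation and removal of chlorine and a less precedented nucleophile.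

**Alternative 2:** The cut is at C4a'–C8a' of the benzene ring of coumarin B, leading to cyclobutenone A4, a squarate-type four-membered ring carrying the C3 oxygen of coumarin A and an alkenyl carbinol.
- *Forward key step:* heating A4 would open the ring to a dienylketene, whose 6π closure and tautomerization would give hydroquinone A3 (a Moore-type rearrangement).
- *In favour:* the substitution pattern of ring B is fixed by construction under neutral thermal conditions with no halogen to remove. The pericyclic cascade is mechanistically more certain than enolate capture in the chosen key step, and on that point the alternative is the better one.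
- *Against:* A3 is far from the target. One of two hydroquinone hydroxyls must be methylated selectively, the acetal unmasked, two carbons added and lactonized to build pyranone B, and the benzyl group removed. Coumarin A would also have to be made first as a C3-oxygenated lactone and survive addition of an alkenyllithium to the four-membered dione.
- *Comparison:* the alternative constructs a benzene ring that the chosen plan simply buys inside scopoletin, and builds neither pyranone in its key step. Step economy is clearly worse, probably twelve steps or more.

**Alternative 3:** The cut is at C8a'–O1', leading to indanone A6.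
- *Forward key step:* a peracid with a strong acid would insert oxygen by Baeyer–Villiger migration of the aryl carbon, which is para to methoxy and therefore migrates well, giving dihydrocoumarin A5.
- *In favour:* while coumarin A is assembled, the partner is a ketone and not a lactone with a Michael-acceptor double bond. The compatibility problem of the chosen enolate step does not arise in that form, which is a real advantage. The regiochemical certainty of the oxygen insertion is the equal of the aryne polarization.
- *Against:* A5 is at the wrong oxidation level, so a dehydrogenation to C3'=C4' must follow before debenzylation. The peracid must spare the electron-rich C3=C4 enol ether and the dialkoxyarenes. Methylene migration would give an isochromanone. A6 itself requires coumarin A to be built beside an enolizable, aldol-active ketone.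
- *Comparison:* coumarin B is made in three operations instead of being bought, so the route is longer than the chosen one.

Key step: step 7

## Route

**Step 1**
Reactants: 1 4-(benzyloxy)-3-methoxybenzaldehyde
Product: 4 4-(benzyloxy)-2-chloro-3-methoxybenzaldehyde, via lithium amino alkoxide 2 (not isolated), via chlorinated amino alkoxide 3 (not isolated)
Conditions: LiN(Me)CH2CH2NMe2 (from MeNHCH2CH2NMe2, n-BuLi), THF, −20 °C; n-BuLi, −20 °C; C2Cl6, −78 °C → rt; aq. HCl, 0 °C
Reagents that add atoms: hexachloroethane, ClC(Cl)(Cl)C(Cl)(Cl)Cl
Why: Alpha-amino alkoxide-directed ortho-lithiation; the lithium amide adds to the formyl group to give 2, which masks the aldehyde and cooperates with the 3-methoxy group to direct n-BuLi to C2, the position between them. The aryllithium abstracts chlorine from C2Cl6 to give 3, and the cold acidic work-up releases the aldehyde and the diamine.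

**Step 2**
Reactants: 4 4-(benzyloxy)-2-chloro-3-methoxybenzaldehyde
Product: 6 4-(benzyloxy)-2-chloro-3-methoxyphenol, via aryl formate 5 (not isolated)
Conditions: mCPBA, CH2Cl2, 0 °C → rt; then K2CO3 (cat.), MeOH, rt
Reagents that add atoms: 3-chloroperbenzoic acid (mCPBA), OOC(=O)c1cccc(Cl)c1
Why: Dakin-type Baeyer–Villiger oxidation; the electron-rich aryl group (para-benzyloxy) migrates in the Criegee intermediate to give formate 5, and methanolysis releases the phenol.

**Step 3**
Reactants: 6 4-(benzyloxy)-2-chloro-3-methoxyphenol
Product: 7 4-(benzyloxy)-2-chloro-3-methoxyphenyl propan-2-ylcarbamate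
Conditions: i-PrNCO, Et3N (cat.), CH2Cl2, rt
Reagents that add atoms: isopropyl isocyanate, CC(C)N=C=O
Why: Base-catalysed addition of the phenol to the isocyanate (carbamoylation); the N–H carbamate is chosen because it is a strong ortho director once N-silylated and can later be removed under mild base.

**Step 4**
Reactants: 7 4-(benzyloxy)-2-chloro-3-methoxyphenyl propan-2-ylcarbamate
Product: 10 4-(benzyloxy)-2-chloro-3-methoxy-6-(trimethylsilyl)phenyl propan-2-ylcarbamate, via N-silyl chlorocarbamate 8 (not isolated), via N-silyl arylsilane 9 (not isolated)
Conditions: TBSOTf, TMEDA, Et2O, 0 °C → rt; n-BuLi, TMEDA, −78 °C; TMSCl, −78 °C → rt; aq. NaHSO4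
Reagents that add atoms: chlorotrimethylsilane, C[Si](C)(C)Cl
Why: Directed ortho-metalation; in situ N-silylation masks the N–H, C6 is the only position ortho to the carbamate, and at −78 °C the aryllithium is silylated before an anionic Fries shift can compete. No hydrogen sits ortho to chlorine, so no aryne can form here, and the acidic work-up removes the N-silyl group.

**Step 5**
Reactants: 10 4-(benzyloxy)-2-chloro-3-methoxy-6-(trimethylsilyl)phenyl propan-2-ylcarbamate
Product: 12 4-(benzyloxy)-2-chloro-3-methoxy-6-(trimethylsilyl)phenyl trifluoromethanesulfonate, via silylphenol 11 (not isolated)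
Conditions: DBU, Et2NH, MeCN, 40 °C; then PhNTf2, rt
Reagents that add atoms: N-phenylbis(trifluoromethanesulfonimide), O=S(=O)(N(c1ccccc1)S(=O)(=O)C(F)(F)F)C(F)(F)F
Why: E1cB fragmentation of the N-monosubstituted carbamate gives the phenoxide of 11 and isopropyl isocyanate, which diethylamine traps as a urea; the phenoxide is triflated in the same flask. The basic, fluoride-free medium avoids protodesilylation of the electron-rich arylsilane.

**Step 6**
Reactants: 13 scopoletin (7-hydroxy-6-methoxychromen-2-one), 14 ethyl bromoacetate
Product: 15 ethyl 2-[(6-methoxy-2-oxochromen-7-yl)oxy]acetate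
Conditions: K2CO3, acetone, reflux
Reagents that add atoms: none
Why: Williamson ether synthesis (SN2) at the only phenol of 13; carbonate in acetone leaves the lactone intact.

**Step 7**
Reactants: 12 4-(benzyloxy)-2-chloro-3-methoxy-6-(trimethylsilyl)phenyl trifluoromethanesulfonate, 15 ethyl 2-[(6-methoxy-2-oxochromen-7-yl)oxy]acetate, 16 N,N-dimethylformamide
Product: 22 7-(benzyloxy)-5-chloro-6-methoxy-3-[(6-methoxy-2-oxochromen-7-yl)oxy]chromen-2-one, via aryne 17 (not isolated), via benzoxete 18 (not isolated), via iminium phenoxide 19 (not isolated), via lithium enolate 20 (not isolated), via aminolactone 21 (not isolated)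
Conditions: CsF, DMF (16 as solvent), rt; then 20 [from 15, LiN(SiMe3)2, THF, −78 °C] added at −50 °C → rt, then 50 °C; AcOH
Reagents that add atoms: none
Why: Proposed new method: fluoride-induced 1,2-elimination of 12 gives aryne 17, whose triple bond is polarized by the inductive pull of the neighbouring chlorine, so the oxygen of 16 attacks the carbon remote from chlorine (future C8a) while negative charge develops beside chlorine (future C4a); collapse onto the formamide carbon gives benzoxete 18, which opens to the ortho-quinone methide drawn as iminium phenoxide 19. The closest known reaction type is the CsF-triggered coupling of an aryne, a formamide and a doubly activated methylene compound to a coumarin, together with the capture of such aryne–formamide adducts by organozinc carbon nucleophiles; here the pronucleophile is a singly activated alpha-aryloxy ester, so its lithium enolate 20 is made separately and added only after the aryne has been consumed. The enolate carbon adds to the iminium carbon of 19 (Mannich-type, forming C3–C4), and the liberated phenoxide O1 attacks the ethyl ester by 6-exo-trig acyl substitution (forming O1–C2 and closing the pyranone) to give aminolactone 21. E1cB loss of dimethylamine, driven by the ethoxide released on lactonization and by conjugation, then installs C3=C4. The two stereocenters of 21 are transient and are erased by this elimination, so no stereocontrol is required. Regioselectivity rests on the C5 chlorine; chemoselectivity for the iminium over the lactone and C4' of coumarin B is expected from the low temperature, the much higher electrophilicity of the iminium and the deactivation of a 6,7-dioxygenated coumarin as an acceptor. The order of addition keeps the enolate from arylating on the aryne, and the acetic acid quench recloses any lactone opened by ethoxide.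

**Step 8**
Reactants: 22 7-(benzyloxy)-5-chloro-6-methoxy-3-[(6-methoxy-2-oxochromen-7-yl)oxy]chromen-2-one
Product: 23 7-(benzyloxy)-6-methoxy-3-[(6-methoxy-2-oxochromen-7-yl)oxy]chromen-2-one
Conditions: Pd(OAc)2 (cat.), PCy3 (cat.), HCO2Na, DMF, 90 °C
Reagents that add atoms: none
Why: Palladium-catalysed hydrodechlorination; zerovalent palladium carrying the electron-rich phosphine inserts into the C–Cl bond, formate exchanges for chloride and decarboxylates to an aryl palladium hydride, and reductive elimination gives the C5–H bond. Under these homogeneous conditions the benzyl ether is not hydrogenolysed.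

**Step 9**
Reactants: 23 7-(benzyloxy)-6-methoxy-3-[(6-methoxy-2-oxochromen-7-yl)oxy]chromen-2-one
Product: 24 7-hydroxy-6-methoxy-3-[(6-methoxy-2-oxochromen-7-yl)oxy]chromen-2-one
Conditions: BCl3, C6HMe5, CH2Cl2, −78 °C; then MeOH
Reagents that add atoms: none
Why: Lewis acid cleavage of the aryl benzyl ether; pentamethylbenzene captures the benzyl cation by Friedel–Crafts alkylation so that the electron-rich rings are not C-benzylated. At −78 °C the methyl ethers, the vinyl–aryl ether and both lactones are retained.

## Compound list

1 | 4-(benzyloxy)-3-methoxybenzaldehyde (O-benzylvanillin) | COc1cc(C=O)ccc1OCc1ccccc1 | starting material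
2 | lithium [4-(benzyloxy)-3-methoxyphenyl]{[2-(dimethylamino)ethyl](methyl)amino}methanolate (racemic) | [Li+].COc1cc(C([O-])N(C)CCN(C)C)ccc1OCc1ccccc1 | intermediate
3 | lithium [4-(benzyloxy)-2-chloro-3-methoxyphenyl]{[2-(dimethylamino)ethyl](methyl)amino}methanolate (racemic) | [Li+].COc1c(OCc2ccccc2)ccc(C([O-])N(C)CCN(C)C)c1Cl | intermediate
4 | 4-(benzyloxy)-2-chloro-3-methoxybenzaldehyde | COc1c(OCc2ccccc2)ccc(C=O)c1Cl | intermediate
5 | 4-(benzyloxy)-2-chloro-3-methoxyphenyl formate | COc1c(OCc2ccccc2)ccc(OC=O)c1Cl | intermediate
6 | 4-(benzyloxy)-2-chloro-3-methoxyphenol | COc1c(OCc2ccccc2)ccc(O)c1Cl | intermediate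
7 | 4-(benzyloxy)-2-chloro-3-methoxyphenyl propan-2-ylcarbamate | COc1c(OCc2ccccc2)ccc(OC(=O)NC(C)C)c1Cl | intermediate
8 | 4-(benzyloxy)-2-chloro-3-methoxyphenyl [tert-butyl(dimethyl)silyl](propan-2-yl)carbamate | COc1c(OCc2ccccc2)ccc(OC(=O)N(C(C)C)[Si](C)(C)C(C)(C)C)c1Cl | intermediate
9 | 4-(benzyloxy)-2-chloro-3-methoxy-6-(trimethylsilyl)phenyl [tert-butyl(dimethyl)silyl](propan-2-yl)carbamate | COc1c(OCc2ccccc2)cc([Si](C)(C)C)c(OC(=O)N(C(C)C)[Si](C)(C)C(C)(C)C)c1Cl | intermediate
10 | 4-(benzyloxy)-2-chloro-3-methoxy-6-(trimethylsilyl)phenyl propan-2-ylcarbamate | COc1c(OCc2ccccc2)cc([Si](C)(C)C)c(OC(=O)NC(C)C)c1Cl | intermediate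
11 | 4-(benzyloxy)-2-chloro-3-methoxy-6-(trimethylsilyl)phenol (formed as its amidinium phenoxide) | COc1c(OCc2ccccc2)cc([Si](C)(C)C)c(O)c1Cl | intermediate
12 | 4-(benzyloxy)-2-chloro-3-methoxy-6-(trimethylsilyl)phenyl trifluoromethanesulfonate | COc1c(OCc2ccccc2)cc([Si](C)(C)C)c(OS(=O)(=O)C(F)(F)F)c1Cl | intermediate
13 | scopoletin (7-hydroxy-6-methoxychromen-2-one) | COc1cc2ccc(=O)oc2cc1O | starting material
14 | ethyl bromoacetate | CCOC(=O)CBr | starting material
15 | ethyl 2-[(6-methoxy-2-oxochromen-7-yl)oxy]acetate | CCOC(=O)COc1cc2oc(=O)ccc2cc1OC | intermediate
16 | N,N-dimethylformamide | CN(C)C=O | starting material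
17 | 5-(benzyloxy)-3-chloro-4-methoxy-1,2-didehydrobenzene (aryne) | ClC1=C(OC)C(OCc2ccccc2)=CC#C1 | intermediate
18 | 5-(benzyloxy)-3-chloro-4-methoxy-N,N-dimethyl-2H-1-benzoxet-2-amine (racemic) | CN(C)C1Oc2cc(OCc3ccccc3)c(OC)c(Cl)c21 | intermediate
19 | 5-(benzyloxy)-3-chloro-2-[(dimethyliminio)methyl]-4-methoxyphenolate (zwitterionic form of the ortho-quinone methide) | C[N+](C)=Cc1c([O-])cc(OCc2ccccc2)c(OC)c1Cl | intermediate
20 | lithium (E)-1-ethoxy-2-[(6-methoxy-2-oxochromen-7-yl)oxy]ethen-1-olate (chelated geometry drawn; the geometry has no consequence) | [Li+].CCO/C([O-])=C/Oc1cc2oc(=O)ccc2cc1OC | intermediate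
21 | 7-(benzyloxy)-5-chloro-4-(dimethylamino)-6-methoxy-3-[(6-methoxy-2-oxochromen-7-yl)oxy]-3,4-dihydrochromen-2-one (racemic mixture of diastereomers; both stereocenters are erased on elimination) | COc1c(OCc2ccccc2)cc2OC(=O)C(Oc3cc4oc(=O)ccc4cc3OC)C(N(C)C)c2c1Cl | intermediate
22 | 7-(benzyloxy)-5-chloro-6-methoxy-3-[(6-methoxy-2-oxochromen-7-yl)oxy]chromen-2-one | COc1c(OCc2ccccc2)cc2oc(=O)c(Oc3cc4oc(=O)ccc4cc3OC)cc2c1Cl | intermediate
23 | 7-(benzyloxy)-6-methoxy-3-[(6-methoxy-2-oxochromen-7-yl)oxy]chromen-2-one | COc1cc2cc(Oc3cc4oc(=O)ccc4cc3OC)c(=O)oc2cc1OCc1ccccc1 | intermediate
24 | 7-hydroxy-6-methoxy-3-[(6-methoxy-2-oxochromen-7-yl)oxy]chromen-2-one | COc1cc2cc(Oc3cc4oc(=O)ccc4cc3OC)c(=O)oc2cc1O | target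

## Step count and least certain steps

Total step count: 9. Longest linear sequence: 8 steps (steps 1 to 5, then 7, 8 and 9); step 6 is the one-step side branch.

**Step 7 (key step, proposed new method).** Three processes are most likely to fail.
- Self-destruction of the enolate during its formation, by Michael addition or Claisen-type attack on the coumarin B unit of a second molecule.
- Decay of the aryne–formamide adduct (dimerization or capture of a second aryne) before the enolate arrives.
- Loss of chloride from the ortho-chloroaryl anion before it closes onto the formamide carbon.

The fallback uses known chemistry and sets out from 12 and 15. The same fluoride-triggered aryne insertion into 16 is run and quenched with water, which hydrolyses adduct 19 to 4-(benzyloxy)-2-chloro-6-hydroxy-3-methoxybenzaldehyde F1. Separately 15 is saponified (LiOH, THF/H2O, then HCl, on which the lactone recloses) to 2-[(6-methoxy-2-oxochromen-7-yl)oxy]acetic acid F2. A Perkin-type condensation of F1 with F2 (Ac2O, Et3N, 110 °C) closes the pyranone by O-acylation and intramolecular Knoevenagel condensation. The fallback returns to the route at 22.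

**Step 1.** n-BuLi may deprotonate the benzylic CH2 of the benzyl ether (followed by Wittig rearrangement) or lithiate the less crowded C6, because the cooperative site is flanked by two substituents and the metalation is run at −20 °C. Incomplete lithiation would return 1. The fallback sets out from 1 and moves the chlorination to the carbamate stage, where the metalation runs at −78 °C. Dakin oxidation (mCPBA, then K2CO3/MeOH) gives, by way of 4-(benzyloxy)-3-methoxyphenyl formate F3, 4-(benzyloxy)-3-methoxyphenol F4, and carbamoylation with isopropyl isocyanate gives 4-(benzyloxy)-3-methoxyphenyl propan-2-ylcarbamate F5. In situ N-silylation (TBSOTf, TMEDA) gives 4-(benzyloxy)-3-methoxyphenyl [tert-butyl(dimethyl)silyl](propan-2-yl)carbamate F6, which n-BuLi/TMEDA should lithiate between the carbamate and the methoxy group; C2Cl6 then gives 8 in the flask. Aqueous NaHSO4 removes the N-silyl group, and the fallback returns to the route at 7.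

**Step 4.** An anionic Fries shift of the carbamoyl group onto the lithiated carbon may occur, and the benzylic CH2 may again be metalated. The new silyl group, which sits para to methoxy, may also be lost by protodesilylation during work-up or the subsequent cleavage. The fallback sets out from 6 and avoids carbamate-directed lithiation altogether. Bromination with N-bromosuccinimide ortho to the hydroxyl and para to methoxy gives 4-(benzyloxy)-6-bromo-2-chloro-3-methoxyphenol F7, and hexamethyldisilazane gives [4-(benzyloxy)-6-bromo-2-chloro-3-methoxyphenoxy]trimethylsilane F8. n-BuLi at −78 °C effects bromine–lithium exchange and a retro-Brook shift of silicon from oxygen to carbon, giving the lithium salt of 11, which Tf2O triflates. The fallback returns to the route at 12.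

**Step 8.** Oxidative addition into the doubly ortho-substituted, electron-rich C–Cl bond may be sluggish. A palladium hydride may reduce the unsubstituted C3'=C4' double bond of coumarin B by conjugate reduction. The fallback sets out from 22 and changes to heterogeneous hydrogenolysis (Pd/C, H2, Et3N, EtOAc/THF, rt), which should remove chlorine and the benzyl group in one operation. It bypasses 23 and arrives directly at 24. The process to watch there is over-reduction of the enoate, so the reaction would be stopped as soon as conversion is complete.

## Further compounds

F1 | step 7 | 4-(benzyloxy)-2-chloro-6-hydroxy-3-methoxybenzaldehyde | COc1c(OCc2ccccc2)cc(O)c(C=O)c1Cl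
F2 | step 7 | 2-[(6-methoxy-2-oxochromen-7-yl)oxy]acetic acid | COc1cc2ccc(=O)oc2cc1OCC(O)=O
F3 | step 1 | 4-(benzyloxy)-3-methoxyphenyl formate | COc1cc(OC=O)ccc1OCc1ccccc1
F4 | step 1 | 4-(benzyloxy)-3-methoxyphenol | COc1cc(O)ccc1OCc1ccccc1
F5 | step 1 | 4-(benzyloxy)-3-methoxyphenyl propan-2-ylcarbamate | COc1cc(OC(=O)NC(C)C)ccc1OCc1ccccc1
F6 | step 1 | 4-(benzyloxy)-3-methoxyphenyl [tert-butyl(dimethyl)silyl](propan-2-yl)carbamate | COc1cc(OC(=O)N(C(C)C)[Si](C)(C)C(C)(C)C)ccc1OCc1ccccc1
F7 | step 4 | 4-(benzyloxy)-6-bromo-2-chloro-3-methoxyphenol | COc1c(OCc2ccccc2)cc(Br)c(O)c1Cl
F8 | step 4 | [4-(benzyloxy)-6-bromo-2-chloro-3-methoxyphenoxy]trimethylsilane | COc1c(OCc2ccccc2)cc(Br)c(O[Si](C)(C)C)c1Cl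
F0 | step 8 | none | none
A1 | alternative 1 | 7-(benzyloxy)-6-methoxy-3-[(6-methoxy-2-oxochromen-7-yl)oxy]chromen-2-one | COc1cc2cc(Oc3cc4oc(=O)ccc4cc3OC)c(=O)oc2cc1OCc1ccccc1
A2 | alternative 1 | (2Z)-3-[4-(benzyloxy)-3-methoxyphenyl]-2-{4-[(1E)-2-carboxyethenyl]-2-methoxyphenoxy}prop-2-enoic acid | COc1cc(/C=C(\Oc2ccc(/C=C/C(O)=O)cc2OC)C(O)=O)ccc1OCc1ccccc1
A3 | alternative 2 | 7-(benzyloxy)-3-[4-(diethoxymethyl)-2,5-dihydroxyphenoxy]-6-methoxychromen-2-one | CCOC(OCC)c1cc(O)c(Oc2cc3cc(OC)c(OCc4ccccc4)cc3oc2=O)cc1O
A4 | alternative 2 | 3-{[7-(benzyloxy)-6-methoxy-2-oxochromen-3-yl]oxy}-4-[(1E)-3,3-diethoxyprop-1-en-1-yl]-4-hydroxycyclobut-2-en-1-one (racemic) | CCOC(OCC)/C=C/C1(O)C(Oc2cc3cc(OC)c(OCc4ccccc4)cc3oc2=O)=CC1=O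
A5 | alternative 3 | 7-(benzyloxy)-6-methoxy-3-[(6-methoxy-2-oxo-3,4-dihydrochromen-7-yl)oxy]chromen-2-one | COc1cc2c(cc1Oc1cc3cc(OC)c(OCc4ccccc4)cc3oc1=O)OC(=O)CC2
A6 | alternative 3 | 7-(benzyloxy)-6-methoxy-3-[(6-methoxy-3-oxo-2,3-dihydro-1H-inden-5-yl)oxy]chromen-2-one | COc1cc2c(cc1Oc1cc3cc(OC)c(OCc4ccccc4)cc3oc1=O)C(=O)CC2
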